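The earlier run is this same flask, followed as far as 3.00 h, so I begin from its readings.

common to all: left-handed substrate 0.20 M; right-handed substrate 0.20 M; free catalyst 0.20 mM; racemization catalyst 10 mM; added ligand 26 mM
- eta: partner 0.60 M; the very flask that is asked about, followed so far
- flask: partner 0.600 M; time 6.0 h

eta run (percent of the left-handed substrate and right-handed substrate together charged)

| time / h | left-handed product / % | right-handed product / % |
|---|---|---|
| 0.417 | 22 | 10 |
| 0.833 | 32 | 15 |
| 1.33 | 33 | 14 |
| 1.50 | 36 | 15 |
| 2.00 | 40 | 20 |
| 2.50 | 44 | 20 |
| 3.00 | 46 | 24 |

(scatter of a reading: 2 percentage points)

- free catalyst is single-handed; left-handed substrate and right-handed substrate are mirror images of each other, charged as a racemate, each of them at the stated concentration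
- the numbers in the tables scatter by 2 percentage points (one standard deviation)
- an excess is the difference of the two amounts in percent of their sum
- an excess is below zero if the other one leads

1. left-handed product and right-handed product together, in percent of the left-handed substrate and right-handed substrate charged together, at 6.0 h
2. excess of left-handed product over right-handed product in the product at 6.0 h
3. whether the exchange between left-handed substrate and right-handed substrate keeps pace with the reaction: how far the product's excess at 6.0 h gets from its value without exchange to its value with instant exchange (above 80 % keeps pace, below 20 % hardly takes part, else lags behind)

I read the left-handed column against the right-handed one. The rows up to 1.33 h pool to an excess of 38.1 %, and the rows from 2.00 h on pool to 34.0 %. The forecast's no-exchange reading, by contrast, falls from 46 to 29.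

Without exchange, left-handed product cannot pass the left-handed substrate charged, which is half of the racemate. So the highest excess possible without exchange is the unreacted share over the total yield, which I call the ceiling excess. All the rows of the run pool to an excess of 36.4 %, and the ceiling comes down to that reading at a total yield of one over one plus the excess, 73.3 %, which I call the crossing yield.

The last row proves nothing yet: its excess of 31.4 % stands below its ceiling of 42.9 %.

I take over the forecast's yield of 82 %, and for the excess I commit to the pooled reading. That yield lies above the crossing yield, so an excess held at the pooled reading needs exchange, and I expect the exchange to keep pace.

The forecast differs: “I expect slow, partial exchange”. It gives 82 %, an excess of 25 %, and lags behind.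

The flask gives 77.5 %, an excess of 35.7 %, and keeps pace, at 85 % of the way.

    partner + free catalyst + left-handed substrate → free catalyst + left-handed product (k = 15300 M⁻² h⁻¹)
    partner + free catalyst + right-handed substrate → free catalyst + right-handed product (k = 6760 M⁻² h⁻¹)
    left-handed substrate + racemization catalyst ⇌ right-handed substrate + racemization catalyst, rate k3*[racemization catalyst]*[left-handed substrate] forward; the back reaction follows from the equilibrium constant (k = 344 M⁻¹ h⁻¹)
    racemization catalyst + added ligand ⇌ idle complex, settled at all times (K = 15.0 M⁻¹)
    2 free catalyst → spent catalyst (k = 3010 M⁻¹ h⁻¹)

The flask's yield stands above the crossing yield of 73.3 %, and its left-handed product is 52.6 % of the two substrates charged together. The neighbour charged with 5.0 × 10⁻⁴ M of free catalyst reaches 85.0 % in the same time, also above the crossing yield. Its ceiling excess is 17.6 %, and its excess of 33.4 % stands above that, with left-handed product at 56.7 %.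

The data stem from a simulated flask with made-up constants; noise was put on by code.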